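(The earlier runs and the new flask were generated by integration for substances that don't exist; the scatter is artificial.)

In both earlier runs target stands higher than the isomer of the product, 51 % against 22 % in the last eta row.

| flask | substrate | partner | remark | time |
|---|---|---|---|---|
| eta | 0.30 M | 0.21 M | run made earlier |  |
| epsilon | 0.30 M | 0.33 M | run made earlier |  |
| flask | 0.30 M | 0.150 M |  | 12 min |

- eta (time / min: target / %, isomer of the product / %): 1.00: 45, 18; 1.50: 44, 16; 2.50: 43, 17; 4.00: 44, 19; 8.00: 48, 22; 12.0: 51, 22
- epsilon (time / min: target / %, isomer of the product / %): 1.00: 69, 26; 1.50: 68, 23; 2.50: 72, 28; 4.00: 73, 25; 8.00: 68, 29; 12.0: 69, 30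

(standard deviation of a reading: 2 percentage points)

- the analysis behind the earlier runs scatters by 2 percentage points, standard deviation

- ratio of target to isomer of the product at 0.20 s
- ratio of target to isomer of the product at 12 s
- ratio of target to isomer of the product at 12 min

I follow one partner molecule that ends in a product and ask for its chance of ending as target. I call this the target share w: target over target plus isomer of the product. The last rows of the two runs, pooled, give a reading of w = 0.698.

The totals in those rows tell me how far product goes. The last eta row reads 73.0 % where c(partner)/c(substrate) is 70.0 %, and the last epsilon row, with partner in excess, reads 99.0 %. So I count one partner per product.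

In the new flask partner is the limiting reagent, charged at half the substrate, which puts the ceiling at 50.0 %. My reckoning for this flask at 12 min is 34.9 % target and 15.1 % isomer, a ratio of 2.31. The readings begin at 1.00 min, so I commit to nothing for 0.20 s or 12 s.

The forecast gives 2.8 (2.2 to 4.5), 2.7 (2.2 to 3.4) and 2.25 (1.8 to 2.6), and says the earliest value “could be higher if a fast unseen process occurs”.

The flask gives 38.7, 2.49 and 2.07.

    substrate ⇌ other conformer (K = 0.600, k = 0.0620 s⁻¹)
    substrate + partner → target (k = 1.00 M⁻¹ s⁻¹)
    partner + other conformer → isomer of the product (k = 4.40 M⁻¹ s⁻¹)
    partner ⇌ dormant form (K = 14.0, k = 0.0320 s⁻¹)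

As a target share, the flask's ratios are 0.975 at 0.20 s and 0.674 at 12 min, and that early share is where the forecast parts from the flask. The time 0.20 s lies far before the 0.19 min forward half-life of substrate turning into other conformer. In a neighbouring flask charged with 0.51 M of substrate, the ceiling falls to 29.4 %, and w reckons 20.5 % target and 8.88 % isomer. That flask holds 21.7 % target and 7.38 % isomer at 12.0 min, a ratio of 2.94.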